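**Plan**

- Enabling feature: the head group carries oxygen on C1, nitrogen on C2 and oxygen on C3 in a row. An imidate hung on the C1 oxygen can therefore reach C2 of a C2–C3 epoxide through a five-membered dihydrooxazole ring (O1, C1, C2, N, imidate carbon) and leave the epoxide oxygen as the C3 hydroxyl.
- Retrosynthetic cuts, in order: amide N–C(=O); C2–N (tethered epoxide opening); epoxide oxygen and C2=C3 (Sharpless epoxidation, Horner–Wadsworth–Emmons); C5–C6 (acetylide opening of a glycidyl ether); C10–C11 (copper-catalysed alkyl–alkyl coupling); the cyclopropane CH2.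
- Forward: the cyclopropane ring is made first (step 1) and the chain is grown to the C6–C17 alkyne (steps 2–4). This is joined to the C3–C5 glycidyl unit (step 5) and extended by C1–C2 (steps 9–11). The epoxide ring follows (step 12), then the dihydrooxazole ring is closed (step 14) and opened again (step 15). N-acylation comes last (step 19).
- Stereochemistry: C12/C13 come from a dioxaborolane-controlled cyclopropanation of an E-allylic alcohol, C4 from (R)-trityl glycidyl ether, and C2/C3 from epoxidation under D-(−)-diethyl tartrate, C2 then being inverted by nitrogen. The E-olefin at C6=C7 comes from trans-hydroalumination, and C2′ from an oxazolidinone-auxiliary enolate hydroxylation.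

Key step: step 14

Remark: sphingoid numbering is used for positions (C1 = CH2OH, C2 = C–N, ring carbons C12/C13, C2′ = acyl carbinol); TBS = tert-butyl(dimethyl)silyl, trityl = triphenylmethyl; the (R,R)-dioxaborolane is assumed to show with this alkyl-substituted E-allylic alcohol the facial sense it shows with other E-allylic alcohols.

**Route**

Step 1
Reactants: 1 (E)-hept-2-en-1-ol
Product: 2 [(1S,2S)-2-butylcyclopropyl]methanol
Conditions: ZnEt2, CH2I2, DME, (4R,5R)-2-butyl-N,N,N′,N′-tetramethyl-1,3,2-dioxaborolane-4,5-dicarboxamide (1.2 equiv), CH2Cl2, −10 °C → rt; aq. NH4Cl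
Reagents that add atoms: diiodomethane, ICI
Why: Charette asymmetric Simmons–Smith cyclopropanation, in which the zinc alkoxide binds the chiral dioxaborolane and the Zn(CH2I)2 carbenoid is delivered to one olefin face; stereospecific syn addition to the E-olefin sets the trans ring and the (R,R)-ligand should set both ring centres as (1S,2S).

Step 2
Reactants: 2 [(1S,2S)-2-butylcyclopropyl]methanol
Product: 3 (1S,2S)-1-(bromomethyl)-2-butylcyclopropane
Conditions: CBr4, PPh3, CH2Cl2, 0 °C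
Reagents that add atoms: tetrabromomethane, BrC(Br)(Br)Br
Why: Appel bromination proceeds by SN2 attack of bromide on the alkoxyphosphonium ion, which avoids a cyclopropylcarbinyl cation and leaves both ring stereocentres untouched.

Step 3
Reactants: 3 (1S,2S)-1-(bromomethyl)-2-butylcyclopropane; 4 (5-chloropent-1-yn-1-yl)trimethylsilane
Product: 6 {6-[(1S,2S)-2-butylcyclopropyl]hex-1-yn-1-yl}trimethylsilane, via Grignard reagent 5 (not isolated)
Conditions: 4, Mg, I2 (cat.), THF, reflux; then 3, Li2CuCl4 (3 mol %), NMP, THF, 0 °C → rt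
Reagents that add atoms: none
Why: Copper-catalysed sp3–sp3 coupling of a primary alkyl bromide with an alkyl Grignard reagent proceeds by SN2-type displacement at copper and not through free radicals, so the cyclopropylmethyl unit should couple without ring opening; the silyl cap keeps the alkyne from being deprotonated.

Step 4
Reactants: 6 {6-[(1S,2S)-2-butylcyclopropyl]hex-1-yn-1-yl}trimethylsilane
Product: 7 (1S,2S)-1-butyl-2-(hex-5-yn-1-yl)cyclopropane
Conditions: K2CO3 (0.2 equiv), MeOH, rt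
Reagents that add atoms: none
Why: Base-catalysed methanolysis of the C(sp)–Si bond (protodesilylation) frees the terminal alkyne and touches nothing else.

Step 5
Reactants: 7 (1S,2S)-1-butyl-2-(hex-5-yn-1-yl)cyclopropane; 8 (R)-trityl glycidyl ether
Product: 10 (2R)-9-[(1S,2S)-2-butylcyclopropyl]-1-(trityloxy)non-4-yn-2-ol, via lithium acetylide 9 (not isolated)
Conditions: 7, n-BuLi, THF, −78 °C; BF3·OEt2, then 8, −78 °C; aq. NH4Cl
Reagents that add atoms: none
Why: Yamaguchi-type epoxide opening, in which the acetylide activated by BF3 attacks the unsubstituted epoxide carbon by SN2, so the C–O stereocentre of the glycidyl ether is carried over unchanged as the future C4 (R) carbinol.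

Step 6
Reactants: 10 (2R)-9-[(1S,2S)-2-butylcyclopropyl]-1-(trityloxy)non-4-yn-2-ol
Product: 11 (2R,4E)-9-[(1S,2S)-2-butylcyclopropyl]-1-(trityloxy)non-4-en-2-ol
Conditions: LiAlH4, diglyme, 130 °C; aq. KNaC4H4O6 work-up
Reagents that add atoms: none
Why: Hydroxyl-directed trans-hydroalumination of the homopropargylic alkoxide followed by protonolysis of the vinylalane should give the E-olefin; trityl ether and cyclopropane are inert to hydride.

Step 7
Reactants: 11 (2R,4E)-9-[(1S,2S)-2-butylcyclopropyl]-1-(trityloxy)non-4-en-2-ol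
Product: 12 (2R,4E)-2-[(TBS)oxy]-9-[(1S,2S)-2-butylcyclopropyl]-1-(trityloxy)non-4-ene
Conditions: TBSCl, imidazole, DMF, rt → 40 °C
Reagents that add atoms: tert-butyl(chloro)dimethylsilane, CC(C)(C)[Si](C)(C)Cl
Why: Standard imidazole-promoted silylation of a secondary alcohol; this ether should survive the later base, hydride, oxidant and Lewis-acid steps and fall off in the final acid hydrolysis.

Step 8
Reactants: 12 (2R,4E)-2-[(TBS)oxy]-9-[(1S,2S)-2-butylcyclopropyl]-1-(trityloxy)non-4-ene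
Product: 13 (2R,4E)-2-[(TBS)oxy]-9-[(1S,2S)-2-butylcyclopropyl]non-4-en-1-ol
Conditions: p-TsOH·H2O (0.1 equiv), MeOH/CH2Cl2 (1:1), 0 °C; NaHCO3 quench
Reagents that add atoms: none
Why: Acid-catalysed solvolysis, in which the trityl ether ionises to the stabilised trityl cation (trapped by methanol) much faster than the hindered secondary silyl ether is cleaved under catalytic acid at 0 °C.

Step 9
Reactants: 13 (2R,4E)-2-[(TBS)oxy]-9-[(1S,2S)-2-butylcyclopropyl]non-4-en-1-ol
Product: 14 (2R,4E)-2-[(TBS)oxy]-9-[(1S,2S)-2-butylcyclopropyl]non-4-enal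
Conditions: Dess–Martin periodinane, NaHCO3, CH2Cl2, 0 °C → rt; used crude
Reagents that add atoms: none
Why: Dess–Martin oxidation under buffered, non-epimerising conditions converts the primary alcohol to the α-silyloxy aldehyde without touching the olefin or the C4 stereocentre.

Step 10
Reactants: 14 (2R,4E)-2-[(TBS)oxy]-9-[(1S,2S)-2-butylcyclopropyl]non-4-enal
Product: 15 ethyl (2E,4R,6E)-4-[(TBS)oxy]-11-[(1S,2S)-2-butylcyclopropyl]undeca-2,6-dienoate
Conditions: (EtO)2P(O)CH2CO2Et, LiCl, DBU, MeCN, 0 °C → rt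
Reagents that add atoms: triethyl phosphonoacetate, CCOC(=O)CP(=O)(OCC)OCC
Why: Horner–Wadsworth–Emmons olefination under the mild LiCl/amine variant should give the E-enoate and avoids epimerising the α-silyloxy aldehyde.

Step 11
Reactants: 15 ethyl (2E,4R,6E)-4-[(TBS)oxy]-11-[(1S,2S)-2-butylcyclopropyl]undeca-2,6-dienoate
Product: 16 (2E,4R,6E)-4-[(TBS)oxy]-11-[(1S,2S)-2-butylcyclopropyl]undeca-2,6-dien-1-ol
Conditions: i-Bu2AlH (2.5 equiv), CH2Cl2, −78 °C; aq. KNaC4H4O6
Reagents that add atoms: none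
Why: 1,2-Reduction of the α,β-unsaturated ester by i-Bu2AlH at low temperature gives the E-allylic alcohol without conjugate reduction.

Step 12
Reactants: 16 (2E,4R,6E)-4-[(TBS)oxy]-11-[(1S,2S)-2-butylcyclopropyl]undeca-2,6-dien-1-ol
Product: 17 {(2R,3S)-3-[(1R,3E)-1-[(TBS)oxy]-8-[(1S,2S)-2-butylcyclopropyl]oct-3-en-1-yl]oxiran-2-yl}methanol
Conditions: Ti(OiPr)4 (20 mol %), D-(−)-diethyl tartrate (24 mol %), t-BuOOH (decane), 4 Å MS, CH2Cl2, −20 °C
Reagents that add atoms: tert-butyl hydroperoxide, CC(C)(C)OO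
Why: Sharpless asymmetric epoxidation, in which the titanium tartrate binds the allylic hydroxyl and delivers oxygen to the olefin face dictated by D-(−)-diethyl tartrate, setting C2 (R) and C3 of the trans-epoxide under reagent control; the C6=C7 olefin has no directing hydroxyl and should stay untouched.

Step 13
Reactants: 17 {(2R,3S)-3-[(1R,3E)-1-[(TBS)oxy]-8-[(1S,2S)-2-butylcyclopropyl]oct-3-en-1-yl]oxiran-2-yl}methanol
Product: 18 {(2R,3S)-3-[(1R,3E)-1-[(TBS)oxy]-8-[(1S,2S)-2-butylcyclopropyl]oct-3-en-1-yl]oxiran-2-yl}methyl 2,2,2-trichloroethanimidate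
Conditions: Cl3CCN, DBU (0.1 equiv), CH2Cl2, 0 °C; rapid filtration through Et3N-deactivated silica
Reagents that add atoms: trichloroacetonitrile, ClC(Cl)(Cl)C#N
Why: Base-catalysed addition of the primary alcohol to trichloroacetonitrile (imidate formation) is fast at 0 °C and leaves the epoxide intact.

Step 14
Reactants: 18 {(2R,3S)-3-[(1R,3E)-1-[(TBS)oxy]-8-[(1S,2S)-2-butylcyclopropyl]oct-3-en-1-yl]oxiran-2-yl}methyl 2,2,2-trichloroethanimidate
Product: 19 (1S,2R,4E)-2-[(TBS)oxy]-9-[(1S,2S)-2-butylcyclopropyl]-1-[(4S)-2-(trichloromethyl)-4,5-dihydro-1,3-oxazol-4-yl]non-4-en-1-ol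
Conditions: Et2AlCl (1.0 equiv, hexanes), CH2Cl2, 0 °C → rt; aq. NaHCO3/KNaC4H4O6
Reagents that add atoms: none
Why: Et2AlCl binds the epoxide oxygen, and the imidate nitrogen, held over C2 by the C1–O tether, attacks C2 from the side opposite the C2–O bond, so the C2–N bond forms with inversion while the C3–O bond is never broken and the former epoxide oxygen becomes the free C3 hydroxyl. The closest known reaction type is the Lewis-acid-mediated cyclisation of 2,3-epoxy trichloroacetimidates to 4-(1-hydroxyalkyl)-2-trichloromethyl-4,5-dihydrooxazoles. The dihydrooxazole ring (O1, C1, C2, N and the imidate carbon) closes in the 5-exo-tet mode. The new C2 stereocentre (S) is controlled by SN2 inversion at the (2R) epoxide carbon set in step 12, so the trans-epoxide is translated into the erythro C2-amino/C3-hydroxy pair. The step needs attack at C2 and not at C3 (6-endo, dihydrooxazine) or by chloride; the five-membered tether geometry and the electron-withdrawing C4 silyloxy group, which disfavours positive charge at C3, secure this, while the remote olefin, the cyclopropane and the silyl ether should be inert to the mild Lewis acid at 0 °C.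

Step 15
Reactants: 19 (1S,2R,4E)-2-[(TBS)oxy]-9-[(1S,2S)-2-butylcyclopropyl]-1-[(4S)-2-(trichloromethyl)-4,5-dihydro-1,3-oxazol-4-yl]non-4-en-1-ol
Product: 21 (2S,3S,4R,6E)-2-amino-11-[(1S,2S)-2-butylcyclopropyl]undec-6-ene-1,3,4-triol, via O-trichloroacetyl ammonium chloride 20 (not isolated)
Conditions: 3 M aq. HCl/THF (1:1), rt; then aq. NaOH to pH 11
Reagents that add atoms: none
Why: Acid hydrolysis of the 2-trichloromethyl dihydrooxazole gives the O-trichloroacetyl ammonium salt, whose activated ester and the silyl ether are then hydrolysed in the same acidic medium before basification, so no O-to-N acyl shift can occur and no stereocentre is touched.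

Step 16
Reactants: 22 pentacosanoic acid; 23 (4R)-4-benzyl-1,3-oxazolidin-2-one
Product: 25 (4R)-4-benzyl-3-pentacosanoyl-1,3-oxazolidin-2-one, via mixed pivalic anhydride 24 (not isolated)
Conditions: 22, PivCl, Et3N, THF, −20 → 0 °C; then 23, LiCl, rt
Reagents that add atoms: none
Why: Mixed-anhydride N-acylation of the oxazolidinone (pivaloyl activation, LiCl-assisted acyl transfer) attaches the auxiliary under mild conditions at the less hindered carbonyl of the anhydride.

Step 17
Reactants: 25 (4R)-4-benzyl-3-pentacosanoyl-1,3-oxazolidin-2-one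
Product: 27 (4R)-4-benzyl-3-[(2R)-2-hydroxypentacosanoyl]-1,3-oxazolidin-2-one, via sodium enolate 26 (not isolated)
Conditions: NaN(SiMe3)2, THF, −78 °C; 2-(phenylsulfonyl)-3-phenyloxaziridine, −78 °C; AcOH quench
Reagents that add atoms: 2-(phenylsulfonyl)-3-phenyloxaziridine, O=S(=O)(c1ccccc1)N1OC1c1ccccc1
Why: Auxiliary-controlled enolate hydroxylation, in which the chelated sodium Z-enolate is oxidised by the N-sulfonyloxaziridine on the face opposite the benzyl group of the (R)-oxazolidinone, which should set the (R)-carbinol.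

Step 18
Reactants: 27 (4R)-4-benzyl-3-[(2R)-2-hydroxypentacosanoyl]-1,3-oxazolidin-2-one
Product: 29 (2R)-2-hydroxypentacosanoic acid, via lithium peroxycarboxylate 28 (not isolated)
Conditions: LiOH, 30% H2O2, THF/H2O, 0 °C → rt; Na2SO3; aq. HCl
Reagents that add atoms: hydrogen peroxide, OO
Why: Hydroperoxide cleavage of the N-acyl oxazolidinone, in which LiOOH attacks the exocyclic carbonyl selectively and sulfite reduces the peracid, releasing the hydroxy acid without racemisation together with the recoverable auxiliary.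

Step 19
Reactants: 21 (2S,3S,4R,6E)-2-amino-11-[(1S,2S)-2-butylcyclopropyl]undec-6-ene-1,3,4-triol; 29 (2R)-2-hydroxypentacosanoic acid
Product: 31 (2R)-N-[(2S,3S,4R,6E)-11-[(1S,2S)-2-butylcyclopropyl]-1,3,4-trihydroxyundec-6-en-2-yl]-2-hydroxypentacosanamide, via benzotriazolyl ester 30 (not isolated)
Conditions: EDC·HCl, HOBt, THF/CH2Cl2, 40 °C
Reagents that add atoms: none
Why: Carbodiimide/HOBt amide coupling, in which the primary amine is far more nucleophilic than the hydroxyls of either partner, so the benzotriazolyl ester should acylate nitrogen selectively and the α-hydroxy acid needs no protection.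

**Compound list**

1 | (E)-hept-2-en-1-ol | CCCC/C=C/CO | starting material
2 | [(1S,2S)-2-butylcyclopropyl]methanol | CCCC[C@H]1C[C@@H]1CO | intermediate
3 | (1S,2S)-1-(bromomethyl)-2-butylcyclopropane | CCCC[C@H]1C[C@@H]1CBr | intermediate
4 | (5-chloropent-1-yn-1-yl)trimethylsilane | C[Si](C)(C)C#CCCCCl | starting material
5 | [5-(trimethylsilyl)pent-4-yn-1-yl]magnesium chloride | C[Si](C)(C)C#CCCC[Mg]Cl | intermediate
6 | {6-[(1S,2S)-2-butylcyclopropyl]hex-1-yn-1-yl}trimethylsilane | CCCC[C@H]1C[C@@H]1CCCCC#C[Si](C)(C)C | intermediate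
7 | (1S,2S)-1-butyl-2-(hex-5-yn-1-yl)cyclopropane | CCCC[C@H]1C[C@@H]1CCCCC#C | intermediate
8 | (R)-trityl glycidyl ether, (2R)-2-[(trityloxy)methyl]oxirane | C(c1ccccc1)(c2ccccc2)(c3ccccc3)OC[C@H]4CO4 | starting material
9 | {6-[(1S,2S)-2-butylcyclopropyl]hex-1-yn-1-yl}lithium | CCCC[C@H]1C[C@@H]1CCCCC#C[Li] | intermediate
10 | (2R)-9-[(1S,2S)-2-butylcyclopropyl]-1-(trityloxy)non-4-yn-2-ol | C(c1ccccc1)(c2ccccc2)(c3ccccc3)OC[C@H](O)CC#CCCCC[C@H]4C[C@@H]4CCCC | intermediate
11 | (2R,4E)-9-[(1S,2S)-2-butylcyclopropyl]-1-(trityloxy)non-4-en-2-ol | C(c1ccccc1)(c2ccccc2)(c3ccccc3)OC[C@H](O)C/C=C/CCCC[C@H]4C[C@@H]4CCCC | intermediate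
12 | (2R,4E)-2-[(TBS)oxy]-9-[(1S,2S)-2-butylcyclopropyl]-1-(trityloxy)non-4-ene | C(c1ccccc1)(c2ccccc2)(c3ccccc3)OC[C@H](O[Si](C)(C)C(C)(C)C)C/C=C/CCCC[C@H]4C[C@@H]4CCCC | intermediate
13 | (2R,4E)-2-[(TBS)oxy]-9-[(1S,2S)-2-butylcyclopropyl]non-4-en-1-ol | OC[C@H](O[Si](C)(C)C(C)(C)C)C/C=C/CCCC[C@H]1C[C@@H]1CCCC | intermediate
14 | (2R,4E)-2-[(TBS)oxy]-9-[(1S,2S)-2-butylcyclopropyl]non-4-enal | O=C[C@H](O[Si](C)(C)C(C)(C)C)C/C=C/CCCC[C@H]1C[C@@H]1CCCC | intermediate
15 | ethyl (2E,4R,6E)-4-[(TBS)oxy]-11-[(1S,2S)-2-butylcyclopropyl]undeca-2,6-dienoate | CCOC(=O)/C=C/[C@H](O[Si](C)(C)C(C)(C)C)C/C=C/CCCC[C@H]1C[C@@H]1CCCC | intermediate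
16 | (2E,4R,6E)-4-[(TBS)oxy]-11-[(1S,2S)-2-butylcyclopropyl]undeca-2,6-dien-1-ol | OC/C=C/[C@H](O[Si](C)(C)C(C)(C)C)C/C=C/CCCC[C@H]1C[C@@H]1CCCC | intermediate
17 | {(2R,3S)-3-[(1R,3E)-1-[(TBS)oxy]-8-[(1S,2S)-2-butylcyclopropyl]oct-3-en-1-yl]oxiran-2-yl}methanol | OC[C@H]1O[C@@H]1[C@H](O[Si](C)(C)C(C)(C)C)C/C=C/CCCC[C@H]2C[C@@H]2CCCC | intermediate
18 | {(2R,3S)-3-[(1R,3E)-1-[(TBS)oxy]-8-[(1S,2S)-2-butylcyclopropyl]oct-3-en-1-yl]oxiran-2-yl}methyl 2,2,2-trichloroethanimidate | N=C(C(Cl)(Cl)Cl)OC[C@H]1O[C@@H]1[C@H](O[Si](C)(C)C(C)(C)C)C/C=C/CCCC[C@H]2C[C@@H]2CCCC | intermediate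
19 | (1S,2R,4E)-2-[(TBS)oxy]-9-[(1S,2S)-2-butylcyclopropyl]-1-[(4S)-2-(trichloromethyl)-4,5-dihydro-1,3-oxazol-4-yl]non-4-en-1-ol | ClC(Cl)(Cl)C1=N[C@@H](CO1)[C@H](O)[C@H](O[Si](C)(C)C(C)(C)C)C/C=C/CCCC[C@H]2C[C@@H]2CCCC | intermediate
20 | (2S,3S,4R,6E)-2-amino-4-[(TBS)oxy]-11-[(1S,2S)-2-butylcyclopropyl]-3-hydroxyundec-6-en-1-yl trichloroacetate hydrochloride | Cl.N[C@@H](COC(=O)C(Cl)(Cl)Cl)[C@H](O)[C@H](O[Si](C)(C)C(C)(C)C)C/C=C/CCCC[C@H]1C[C@@H]1CCCC | intermediate
21 | (2S,3S,4R,6E)-2-amino-11-[(1S,2S)-2-butylcyclopropyl]undec-6-ene-1,3,4-triol | N[C@@H](CO)[C@H](O)[C@H](O)C/C=C/CCCC[C@H]1C[C@@H]1CCCC | intermediate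
22 | pentacosanoic acid | CCCCCCCCCCCCCCCCCCCCCCCCC(=O)O | starting material
23 | (4R)-4-benzyl-1,3-oxazolidin-2-one | O=C1N[C@H](Cc2ccccc2)CO1 | starting material
24 | pentacosanoic 2,2-dimethylpropanoic anhydride | CCCCCCCCCCCCCCCCCCCCCCCCC(=O)OC(=O)C(C)(C)C | intermediate
25 | (4R)-4-benzyl-3-pentacosanoyl-1,3-oxazolidin-2-one | CCCCCCCCCCCCCCCCCCCCCCCCC(=O)N1[C@H](Cc2ccccc2)COC1=O | intermediate
26 | sodium (Z)-enolate of 25 | CCCCCCCCCCCCCCCCCCCCCCC/C=C(\O[Na])N1[C@H](Cc2ccccc2)COC1=O | intermediate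
27 | (4R)-4-benzyl-3-[(2R)-2-hydroxypentacosanoyl]-1,3-oxazolidin-2-one | CCCCCCCCCCCCCCCCCCCCCCC[C@@H](O)C(=O)N1[C@H](Cc2ccccc2)COC1=O | intermediate
28 | lithium (2R)-2-hydroxypentacosaneperoxoate | [Li+].CCCCCCCCCCCCCCCCCCCCCCC[C@@H](O)C(=O)O[O-] | intermediate
29 | (2R)-2-hydroxypentacosanoic acid | CCCCCCCCCCCCCCCCCCCCCCC[C@@H](O)C(=O)O | intermediate
30 | 1H-benzotriazol-1-yl (2R)-2-hydroxypentacosanoate | CCCCCCCCCCCCCCCCCCCCCCC[C@@H](O)C(=O)On1nnc2ccccc12 | intermediate
31 | (2R)-N-[(2S,3S,4R,6E)-11-[(1S,2S)-2-butylcyclopropyl]-1,3,4-trihydroxyundec-6-en-2-yl]-2-hydroxypentacosanamide | CCCCCCCCCCCCCCCCCCCCCCC[C@@H](O)C(=O)N[C@@H](CO)[C@H](O)[C@H](O)C/C=C/CCCC[C@H]1C[C@@H]1CCCC | target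

**Count and risks**

Total steps: 19. Longest linear sequence: 16 steps (steps 1–15 and 19, from 1); the glycidyl ether enters at step 5 and the acid branch (steps 16–18) at step 19.

Steps most likely to fail:

Step 3. The three-membered ring may be lost through a cyclopropylcarbinyl radical or cation (homoallyl rearrangement), or the bromide may be reduced or eliminated in competition with the coupling. The fallback sets out from 2 and comes back at 7, replacing the alkylation at the cyclopropylmethyl carbon by olefination and diimide saturation. Alcohol 2 is oxidised with Dess–Martin periodinane to (1S,2S)-2-butylcyclopropane-1-carbaldehyde F1. A Wittig reaction with the ylide from (4-hydroxybutyl)triphenylphosphonium bromide and NaN(SiMe3)2 (2 equiv) gives (4Z)-5-[(1S,2S)-2-butylcyclopropyl]pent-4-en-1-ol F2. Diimide (from KO2CN=NCO2K and AcOH in MeOH) saturates the olefin without cleaving the ring and gives 5-[(1S,2S)-2-butylcyclopropyl]pentan-1-ol F3. Dess–Martin oxidation gives 5-[(1S,2S)-2-butylcyclopropyl]pentanal F4, and Seyferth–Gilbert homologation with dimethyl (1-diazo-2-oxopropyl)phosphonate, K2CO3 and MeOH returns alkyne 7.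

Step 6. Hydroalumination of the internal alkyne may be incomplete or unselective at the high temperature it needs, with over-reduction or isomerisation of the chain. The fallback sets out from 7 and comes back at 11, fixing the E geometry by syn-hydrometalation of the terminal alkyne and never forming the internal alkyne 10. Hydrozirconation of 7 with Cp2Zr(H)Cl followed by iodine gives (1S,2S)-1-butyl-2-[(5E)-6-iodohex-5-en-1-yl]cyclopropane F5. Iodine–lithium exchange with t-BuLi (2 equiv, Et2O, −78 °C) gives {(1E)-6-[(1S,2S)-2-butylcyclopropyl]hex-1-en-1-yl}lithium F6, which in the presence of BF3·OEt2 opens epoxide 8 at its terminal carbon to give homoallylic alcohol 11 directly.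

Step 14. Nitrogen may attack C3 (6-endo closure), chloride from the aluminium reagent may open the epoxide, or the imidate may be lost before it cyclises. The fallback sets out from 17 and comes back at 21, keeping the tethered delivery of nitrogen from the C1 oxygen to C2 but using an anionic carbamate in place of the Lewis-acid-activated imidate. Benzoyl isocyanate (CH2Cl2, rt) converts 17 into {(2R,3S)-3-[(1R,3E)-1-[(TBS)oxy]-8-[(1S,2S)-2-butylcyclopropyl]oct-3-en-1-yl]oxiran-2-yl}methyl benzoylcarbamate F7. K2CO3 in MeCN (or NaH in THF) makes the carbamate nitrogen open the epoxide at C2 with inversion, and an N-to-O benzoyl shift gives (1S,2R,4E)-2-[(TBS)oxy]-9-[(1S,2S)-2-butylcyclopropyl]-1-[(4S)-2-oxo-1,3-oxazolidin-4-yl]non-4-en-1-yl benzoate F8. NaOH in aqueous EtOH at reflux hydrolyses the benzoate and the cyclic carbamate to (2S,3S,4R,6E)-2-amino-4-[(TBS)oxy]-11-[(1S,2S)-2-butylcyclopropyl]undec-6-ene-1,3-diol F9. Aqueous HCl in THF then removes the silyl ether and returns amino triol 21.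

**Further compounds**

F1 | step 3 | (1S,2S)-2-butylcyclopropane-1-carbaldehyde | CCCC[C@H]1C[C@@H]1C=O
F2 | step 3 | (4Z)-5-[(1S,2S)-2-butylcyclopropyl]pent-4-en-1-ol | CCCC[C@H]1C[C@@H]1/C=C\CCCO
F3 | step 3 | 5-[(1S,2S)-2-butylcyclopropyl]pentan-1-ol | CCCC[C@H]1C[C@@H]1CCCCCO
F4 | step 3 | 5-[(1S,2S)-2-butylcyclopropyl]pentanal | CCCC[C@H]1C[C@@H]1CCCCC=O
F5 | step 6 | (1S,2S)-1-butyl-2-[(5E)-6-iodohex-5-en-1-yl]cyclopropane | CCCC[C@H]1C[C@@H]1CCCC/C=C/I
F6 | step 6 | {(1E)-6-[(1S,2S)-2-butylcyclopropyl]hex-1-en-1-yl}lithium | CCCC[C@H]1C[C@@H]1CCCC/C=C/[Li]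
F7 | step 14 | {(2R,3S)-3-[(1R,3E)-1-[(TBS)oxy]-8-[(1S,2S)-2-butylcyclopropyl]oct-3-en-1-yl]oxiran-2-yl}methyl benzoylcarbamate | O=C(NC(=O)c1ccccc1)OC[C@H]2O[C@@H]2[C@H](O[Si](C)(C)C(C)(C)C)C/C=C/CCCC[C@H]3C[C@@H]3CCCC
F8 | step 14 | (1S,2R,4E)-2-[(TBS)oxy]-9-[(1S,2S)-2-butylcyclopropyl]-1-[(4S)-2-oxo-1,3-oxazolidin-4-yl]non-4-en-1-yl benzoate | O=C1N[C@@H](CO1)[C@H](OC(=O)c2ccccc2)[C@H](O[Si](C)(C)C(C)(C)C)C/C=C/CCCC[C@H]3C[C@@H]3CCCC
F9 | step 14 | (2S,3S,4R,6E)-2-amino-4-[(TBS)oxy]-11-[(1S,2S)-2-butylcyclopropyl]undec-6-ene-1,3-diol | N[C@@H](CO)[C@H](O)[C@H](O[Si](C)(C)C(C)(C)C)C/C=C/CCCC[C@H]1C[C@@H]1CCCC
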